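- I cannot put a clock on tris adduct or over-reaction product in the runs so far, because a peak such as 0.7% of tris adduct in the ochre run stands below 1 percentage point, two scatters of a single reading, and so I choose the next flask without any time constant for these side products.

| flask | substrate | coupling partner | temperature | remark | time |
|---|---|---|---|---|---|
| red | 10 mM | 1.3 equiv | 28 °C | run made earlier |  |
| ochre | 15 mM | 1.3 equiv | 44 °C | run made earlier |  |
| alder | 20 mM | 1.30 equiv |  | at 50 °C until 20 h, from then on at 20 °C | 40 h |
| larch | 20 mM | 1.30 equiv | 20 °C |  | 40 h |
| elm | 20 mM | 1.30 equiv | 50 °C |  | 40 h |
| oak | 20 mM | 1.30 equiv | 35 °C |  | 40 h |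

| run | time / h | double product / % | tris adduct / % | over-reaction product / % |
|---|---|---|---|---|
| red | 8.00 | 1.4 | 0.2 | 0 |
| red | 15.0 | 2.4 | 0 | 0.2 |
| red | 25.0 | 3.7 | 0.4 | 0.4 |
| red | 30.0 | 3.2 | 0.5 | 0 |
| red | 40.0 | 4.4 | 0.1 | 0 |
| red | 50.0 | 4.5 | 0 | 0 |
| ochre | 1.33 | 0.7 | 0 | 0.6 |
| ochre | 2.00 | 0.9 | 0.7 | 0 |
| ochre | 3.00 | 2.0 | 0.7 | 0.4 |
| ochre | 6.00 | 2.7 | 0.5 | 0 |
| ochre | 10.0 | 3.3 | 0 | 0 |
| ochre | 15.0 | 4.2 | 0 | 0 |

(scatter of a reading: 0.5 percentage points)



- which flask leads in share of double product in all that became double product or tris adduct or over-reaction product ("all alike" within 1.5 percentage points) (alder / larch / elm / oak / all alike)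
- share of double product in all that became double product or tris adduct or over-reaction product, alder
- share of double product in all that became double product or tris adduct or over-reaction product, larch
- share of double product in all that became double product or tris adduct or over-reaction product, elm
- share of double product in all that became double product or tris adduct or over-reaction product, oak

- The decision is whether heat, cold or a change of temperature earns its place for the sake of the share, which is the selectivity towards double product.
- I therefore divide the growth rate of the side products by that of double product, as an engineer plots one output against another, so that time drops out; since the three start from nothing, the ratio of amounts is this ratio of rates averaged over the run.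
- I call it the side ratio, [c(tris adduct) + c(over-reaction product)] / c(double product), summed over the last three readings of each run, where double product stands clear of the scatter: 0.0496 in the red run and 0.0490 in the ochre run, which is 16.0 K hotter.
- Pooled, the side ratio is 0.0493, but its own scatter of 0.0777 is larger than the ratio, so the like values of the two runs show no temperature effect without excluding one.
- I commit to one share, 95.3%, for the four flasks, and so to all alike, and I pick no temperature for the share.
- The forecast differs on larch, giving 96% for alder, 82% for larch, 96% for elm and 97% for oak, with oak in front, because larch “equals only about 11 h of the red run, so tris remains”.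
- The flasks give 96.7% for alder, 97.0% for larch, 96.6% for elm and 96.6% for oak, so the answer is all alike; changing just the temperature from the red run to larch leaves the computed share at 97.4%, against 96.9%. Put to use on larch, the side ratio turns the 5.75% of double product at 40.0 h into 0.284% of side products, below one scatter, while the flask holds 0.138% of tris adduct and 0.0417% of over-reaction product.

    substrate + coupling partner → first product (k = 0.0161 L mol⁻¹ min⁻¹, Ea = 51.0 kJ mol⁻¹)
    coupling partner + first product → double product (k = 0.0787 L mol⁻¹ min⁻¹, Ea = 62.0 kJ mol⁻¹)
    coupling partner + double product → tris adduct (k = 0.00568 L mol⁻¹ min⁻¹, Ea = 66.0 kJ mol⁻¹)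
    2 coupling partner → homo dimer (k = 0.0921 L mol⁻¹ min⁻¹, Ea = 73.0 kJ mol⁻¹)
    coupling partner + double product → over-reaction product (k = 0.00172 L mol⁻¹ min⁻¹, Ea = 60.0 kJ mol⁻¹)
    (constants at 20 °C)

- On the neighbour of alder charged with 12 mM of substrate, a charge between those of the two runs, the side ratio gives 95.3% again, and 0.186% of side products on 3.77% of double product; the computed share there is 96.7%.

The data were computed with made-up constants; noise was put on by code.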